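The route rests on disconnecting the cis C3=C4 olefin of the 2,2-dimethyl-2H-pyran ring, the only non-aromatic ring olefin of the target, flanked by quaternary C2 and aromatic C4a. Ring-closing metathesis forms this bond as the last step and closes the pyran in its linear fusion to ring A without protecting groups. The precursor is a fully substituted ring A dihydrochalcone with a vinyl group at the future C4a and a 1,1-dimethylallyl ether on the neighbouring oxygen (future O1). One tertiary allyl carbonate is used twice: the first ether is converted by aromatic Claisen rearrangement into the C8 prenyl group, the second becomes C2 and C3 of the pyran.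

Key step: step 7

Remark: the target has no stereocentre; the ring olefin is Z by ring size. Ring A positions are primed and numbered from the carbon that bears the ketone (C1'); the hydroxyphenethyl ring is ring B. The route assumes that the ring A hydroxyl para to the ketone, as the most acidic of the three phenols, is the one that is alkylated.

Step 1
Reactants: 1 2-methylbut-3-en-2-ol; 2 di-tert-butyl dicarbonate
Product: 4 tert-butyl 2-methylbut-3-en-2-yl carbonate, via lithium 2-methylbut-3-en-2-olate 3 (not isolated)
Conditions: n-BuLi, THF, −78 °C; then 2, −78 °C to rt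
Reagents that add atoms: di-tert-butyl dicarbonate (2), CC(C)(C)OC(=O)OC(=O)OC(C)(C)C
Why: Deprotonation and O-acylation of the lithium alkoxide by the dicarbonate (carbonate formation); the expelled tert-butyl carbonate collapses to CO2 and tert-butoxide, which makes the acyl transfer irreversible.

Step 2
Reactants: 5 4-bromobenzene-1,3-diol (4-bromoresorcinol); 6 3-(4-hydroxyphenyl)propanoic acid
Product: 7 1-(5-bromo-2,4-dihydroxyphenyl)-3-(4-hydroxyphenyl)propan-1-one
Conditions: BF3·OEt2 (solvent), 85 °C; then aq. NaOAc
Reagents that add atoms: 3-(4-hydroxyphenyl)propanoic acid (6), OC(=O)CCc1ccc(O)cc1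
Why: Friedel–Crafts acylation with a carboxylic acid in BF3·OEt2 (Nencki type); the resorcinol ring is far more nucleophilic than ring B of the acid, and attack should occur only at C6 of 5 (ortho to one hydroxyl, para to the other), since C2 is flanked by two hydroxyls and C5 is meta to both; the boron chelate of the ortho-hydroxy ketone is hydrolysed on work-up.

Step 3
Reactants: 7 1-(5-bromo-2,4-dihydroxyphenyl)-3-(4-hydroxyphenyl)propan-1-one; 4 tert-butyl 2-methylbut-3-en-2-yl carbonate
Product: 8 1-[5-bromo-2-hydroxy-4-(2-methylbut-3-en-2-yloxy)phenyl]-3-(4-hydroxyphenyl)propan-1-one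
Conditions: Pd(PPh3)4 (5 mol %), THF, 0 °C
Reagents that add atoms: tert-butyl 2-methylbut-3-en-2-yl carbonate (4), CC(C)(C)OC(=O)OC(C)(C)C=C
Why: Palladium-catalysed decarboxylative O-allylation (Tsuji–Trost type): zerovalent palladium ionises the tertiary carbonate, the tert-butoxide set free deprotonates the most acidic phenol (para to the ketone, ortho to bromine), and this phenoxide attacks the more substituted allyl terminus under kinetic control to give the branched ether, while the hydrogen-bonded ortho-hydroxyl and the less acidic ring B phenol should stay free and the aryl bromide is not touched at 0 °C.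

Step 4
Reactants: 8 1-[5-bromo-2-hydroxy-4-(2-methylbut-3-en-2-yloxy)phenyl]-3-(4-hydroxyphenyl)propan-1-one
Product: 10 1-[5-bromo-2,4-dihydroxy-3-(3-methylbut-2-en-1-yl)phenyl]-3-(4-hydroxyphenyl)propan-1-one, via ortho-dienone 9 (not isolated)
Conditions: PhNEt2, 130 °C
Reagents that add atoms: none
Why: Aromatic Claisen rearrangement ([3,3]-sigmatropic): with C5' blocked by bromine only C3' can accept the allyl terminus, the 1,1-dimethylallyl group is inverted into a prenyl group, and dienone 9 tautomerises to the phenol; the basic solvent suppresses acid-induced cyclisation of the ortho-prenylphenol.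

Step 5
Reactants: 10 1-[5-bromo-2,4-dihydroxy-3-(3-methylbut-2-en-1-yl)phenyl]-3-(4-hydroxyphenyl)propan-1-one; 11 2-ethenyl-4,4,5,5-tetramethyl-1,3,2-dioxaborolane
Product: 12 1-[5-ethenyl-2,4-dihydroxy-3-(3-methylbut-2-en-1-yl)phenyl]-3-(4-hydroxyphenyl)propan-1-one
Conditions: Pd(OAc)2 (5 mol %), SPhos (10 mol %), K3PO4, 1,4-dioxane/H2O, 80 °C
Reagents that add atoms: 2-ethenyl-4,4,5,5-tetramethyl-1,3,2-dioxaborolane (11), C=CB1OC(C)(C)C(C)(C)O1
Why: Suzuki–Miyaura coupling; the electron-rich biarylphosphine SPhos should allow oxidative addition into the oxygen-rich aryl bromide, free phenols and the trisubstituted prenyl olefin are tolerated, and the vinyl group is installed before the second etherification because a tertiary allyl aryl ether would be ionised by zerovalent palladium at this temperature.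

Step 6
Reactants: 12 1-[5-ethenyl-2,4-dihydroxy-3-(3-methylbut-2-en-1-yl)phenyl]-3-(4-hydroxyphenyl)propan-1-one; 4 tert-butyl 2-methylbut-3-en-2-yl carbonate
Product: 13 1-[5-ethenyl-2-hydroxy-4-(2-methylbut-3-en-2-yloxy)-3-(3-methylbut-2-en-1-yl)phenyl]-3-(4-hydroxyphenyl)propan-1-one
Conditions: Pd(PPh3)4 (10 mol %), THF, 0 °C; filtration through Et3N-deactivated silica
Reagents that add atoms: tert-butyl 2-methylbut-3-en-2-yl carbonate (4), CC(C)(C)OC(=O)OC(C)(C)C=C
Why: Second palladium-catalysed decarboxylative O-allylation (Tsuji–Trost type) with the same carbonate: the hydroxyl para to the ketone remains by far the most acidic phenol, and kinetic attack at the tertiary allyl terminus at 0 °C should give the branched ether even though the phenol is now flanked by prenyl and vinyl groups; all ortho and para positions are blocked, so no Claisen pathway is open to the product.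

Step 7
Reactants: 13 1-[5-ethenyl-2-hydroxy-4-(2-methylbut-3-en-2-yloxy)-3-(3-methylbut-2-en-1-yl)phenyl]-3-(4-hydroxyphenyl)propan-1-one
Product: 14 1-[7-hydroxy-2,2-dimethyl-8-(3-methylbut-2-en-1-yl)-2H-chromen-6-yl]-3-(4-hydroxyphenyl)propan-1-one
Conditions: second-generation Grubbs catalyst (H2IMes)(PCy3)Cl2Ru=CHPh (5 mol %), CH2Cl2 (0.005 M), 40 °C
Reagents that add atoms: none
Why: Ring-closing olefin metathesis by the Chauvin mechanism: the ruthenium benzylidene first exchanges with the unhindered styrene-type vinyl group at C5' of ring A, the resulting ruthenium arylidene adds across the neighbouring O–CMe2–CH=CH2 vinyl group in a [2+2] cycloaddition, and cycloreversion of the ruthenacyclobutane releases the C3=C4 bond and, after turnover, ethylene. The closest known reaction type is the ring-closing metathesis of 2-(1,1-dimethylallyloxy)styrenes to 2,2-dimethyl-2H-chromenes. The ring closed is the six-membered pyran, formed by joining the two internal alkene carbons of a 1,7-diene, so the new olefin is endocyclic and necessarily Z. No stereocentre is created. The step needs chemoselectivity over the trisubstituted prenyl olefin, whose reaction with the ether vinyl group would close a seven-membered oxepine and expel isobutene; this should be secured by the much faster initiation at the monosubstituted styrene, the preference for the six-membered ring, and the gem-dimethyl group that turns the ether vinyl group toward the styrene. The linear fusion of the pyran follows from the position of the vinyl group on ring A, which traces back to the bromine of 4-bromoresorcinol.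

Compound list
1 | 2-methylbut-3-en-2-ol | CC(C)(O)C=C | starting material
2 | di-tert-butyl dicarbonate | CC(C)(C)OC(=O)OC(=O)OC(C)(C)C | starting material
3 | lithium 2-methylbut-3-en-2-olate | [Li+].[O-]C(C)(C)C=C | intermediate
4 | tert-butyl 2-methylbut-3-en-2-yl carbonate | CC(C)(C)OC(=O)OC(C)(C)C=C | intermediate
5 | 4-bromobenzene-1,3-diol | Oc1ccc(Br)c(O)c1 | starting material
6 | 3-(4-hydroxyphenyl)propanoic acid | OC(=O)CCc1ccc(O)cc1 | starting material
7 | 1-(5-bromo-2,4-dihydroxyphenyl)-3-(4-hydroxyphenyl)propan-1-one | O=C(CCc1ccc(O)cc1)c1cc(Br)c(O)cc1O | intermediate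
8 | 1-[5-bromo-2-hydroxy-4-(2-methylbut-3-en-2-yloxy)phenyl]-3-(4-hydroxyphenyl)propan-1-one | O=C(CCc1ccc(O)cc1)c1cc(Br)c(OC(C)(C)C=C)cc1O | intermediate
9 | 2-bromo-5-hydroxy-4-[3-(4-hydroxyphenyl)propanoyl]-6-(3-methylbut-2-en-1-yl)cyclohexa-2,4-dien-1-one (racemic, transient) | O=C(CCc1ccc(O)cc1)C1=C(O)C(CC=C(C)C)C(=O)C(Br)=C1 | intermediate
10 | 1-[5-bromo-2,4-dihydroxy-3-(3-methylbut-2-en-1-yl)phenyl]-3-(4-hydroxyphenyl)propan-1-one | O=C(CCc1ccc(O)cc1)c1cc(Br)c(O)c(CC=C(C)C)c1O | intermediate
11 | 2-ethenyl-4,4,5,5-tetramethyl-1,3,2-dioxaborolane | C=CB1OC(C)(C)C(C)(C)O1 | starting material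
12 | 1-[5-ethenyl-2,4-dihydroxy-3-(3-methylbut-2-en-1-yl)phenyl]-3-(4-hydroxyphenyl)propan-1-one | O=C(CCc1ccc(O)cc1)c1cc(C=C)c(O)c(CC=C(C)C)c1O | intermediate
13 | 1-[5-ethenyl-2-hydroxy-4-(2-methylbut-3-en-2-yloxy)-3-(3-methylbut-2-en-1-yl)phenyl]-3-(4-hydroxyphenyl)propan-1-one | O=C(CCc1ccc(O)cc1)c1cc(C=C)c(OC(C)(C)C=C)c(CC=C(C)C)c1O | intermediate
14 | 1-[7-hydroxy-2,2-dimethyl-8-(3-methylbut-2-en-1-yl)-2H-chromen-6-yl]-3-(4-hydroxyphenyl)propan-1-one | CC(C)=CCc1c(O)c(C(=O)CCc2ccc(O)cc2)cc2c1OC(C)(C)C=C2 | target

Total step count: 7
Longest linear sequence: 6 steps (steps 2 to 7 from 5; the branch through step 1 and steps 3 to 7 is equally long)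

Steps most likely to fail

Step 7 (key step). The ruthenium carbene may engage the trisubstituted prenyl olefin, leading to closure of the seven-membered ring with loss of isobutene or to cross-metathesis scrambling. The crowded tertiary allyl aryl ether may also ionise before it cyclises. The fallback sets out from 10 and comes back to the route at 14. A Heck reaction of 10 with 2-methylbut-3-en-2-ol (1) (Pd(OAc)2, P(o-tol)3, Et3N, DMF, 100 °C) should give (E)-1-[2,4-dihydroxy-5-(3-hydroxy-3-methylbut-1-en-1-yl)-3-(3-methylbut-2-en-1-yl)phenyl]-3-(4-hydroxyphenyl)propan-1-one F1. Brief warming with PPTS in toluene should ionise the tertiary allylic alcohol, and the neighbouring phenol then closes the pyran at the O1–C2 bond with loss of water to give 14.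

Step 6. The hindered phenoxide may attack the primary allyl terminus, or the branched ether may re-ionise on palladium and drift to the linear prenyl ether. Alkylation of the ring B phenol may also compete. The fallback sets out from 12 and comes back at 13. Copper-catalysed propargylation with 3-chloro-3-methylbut-1-yne (CuCl2·2H2O cat., DBU, MeCN, 0 °C), which uses a slimmer electrophile and exactly one equivalent of base, should give 1-[5-ethenyl-2-hydroxy-4-(2-methylbut-3-yn-2-yloxy)-3-(3-methylbut-2-en-1-yl)phenyl]-3-(4-hydroxyphenyl)propan-1-one F2. Semihydrogenation of the terminal alkyne (H2, Pd/CaCO3 poisoned with Pb(OAc)2, quinoline, EtOAc, rt), stopped after one equivalent of hydrogen, should then give 13.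

Step 4. At the temperature of the rearrangement the tertiary allyl ether may undergo heterolysis with loss of isoprene, which returns phenol 7, or the new ortho-prenylphenol may cyclise onto its olefin. The fallback sets out from 7 and comes back at 10, bypassing 8. Direct C-prenylation of the phenolate of 7 with 1-bromo-3-methylbut-2-ene and DBU in THF at rt should place the prenyl group at C3', the only activated free carbon of ring A. No new compound arises on this path (F0).

Further compounds
F1 | step 7 | (E)-1-[2,4-dihydroxy-5-(3-hydroxy-3-methylbut-1-en-1-yl)-3-(3-methylbut-2-en-1-yl)phenyl]-3-(4-hydroxyphenyl)propan-1-one | CC(C)=CCc1c(O)c(C(=O)CCc2ccc(O)cc2)cc(/C=C/C(C)(C)O)c1O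
F2 | step 6 | 1-[5-ethenyl-2-hydroxy-4-(2-methylbut-3-yn-2-yloxy)-3-(3-methylbut-2-en-1-yl)phenyl]-3-(4-hydroxyphenyl)propan-1-one | O=C(CCc1ccc(O)cc1)c1cc(C=C)c(OC(C)(C)C#C)c(CC=C(C)C)c1O
F0 | step 4 | none | none
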